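(All constants are those of an exercise; the result is computed.)

A neighbour of these flasks is charged with 0.037 M of partner where these two hold 0.149 M, and that gap sends me to one question before any other: how much product can the partner pay for?

the same everywhere: left-handed substrate 0.099 M; partner 0.149 M; right-handed substrate 0.099 M; time 2.0 h

| run | temperature |
|---|---|
| Wednesday's | 25 °C |
| Thursday's | 50 °C |

- the flask that comes out highest in amount of left-handed product, in percent of the left-handed substrate and right-handed substrate together charged, or "all alike" when all lie within 1.5 percentage points (Wednesday's / Thursday's / all alike)
- left-handed product at the end, in percent of the left-handed substrate and right-handed substrate together charged, Wednesday's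
- left-handed product at the end, in percent of the left-handed substrate and right-handed substrate together charged, Thursday's

- partner is single-handed; left-handed substrate and right-handed substrate are mirror images of each other, charged as a racemate, each of them at the stated concentration
- the constants hold at 25 °C; other temperatures follow from the activation energies and enthalpies
- the handed part of partner does not stay in what it makes, so the products of the two hands are mirror images too

    partner + left-handed substrate → left-handed product (k1 = 0.026 L mol⁻¹ s⁻¹, Ea1 = 64.0 kJ mol⁻¹)
    partner + right-handed substrate → right-handed product (k2 = 0.0021 L mol⁻¹ s⁻¹, Ea2 = 53.0 kJ mol⁻¹)
    left-handed product ⇌ right-handed product (k3 = 1.1 × 10⁻⁴ s⁻¹, Ea3 = 103 kJ mol⁻¹)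
    partner ⇌ dormant form (K4 = 1.8, k4 = 7.9 × 10⁻⁴ s⁻¹, Ea4 = 83.0 kJ mol⁻¹, ΔH4 = 22.0 kJ mol⁻¹)
    (constants at 25 °C)

Partner joins a substrate of either hand and makes the product of that hand, the two products turn into each other, and partner passes reversibly into a dormant form. Each forming rate is a rate constant times free partner times substrate, so free partner is the concentration that stands in both rates, and each product formed uses up one partner. I therefore carry the partner share, partner charged over both substrates charged together, 75.3%, which is the highest total of the two products that the charge can pay for. It lies below 100%, so partner is the limiting reagent against the two hands together, and the share is the same in both flasks because their charges are the same. The dormant form holds partner back but returns it, with a relaxation half-life of 0.157 h in Wednesday's flask, shorter than the 2.0 h of the run, so I count it inside the share.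

The two products have equal energy, so once they have levelled out the left-handed product is half of the total formed so far, and it reaches 37.6%, half the partner share, when the whole share has gone into product. In Wednesday's flask left-handed substrate reacts faster than right-handed, so left-handed product starts ahead, and the products level out with a half-life of 0.875 h, which shrinks an early excess to a fraction 0.205 by the end. In Thursday's flask that half-life falls to 0.0352 h, far shorter than the run, so left-handed product there is half of whatever total has formed. My hand reckoning goes this far: I commit to Thursday's flask ending below 37.6% and Wednesday's near that line, and I expect the two to fall within 1.5 percentage points of each other, though I cannot place them more finely.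

The forecast gives 34.2% for Wednesday's and 34.3% for Thursday's, hence all alike, on the ground that “Partner is the limiting factor because it drains into the dormant form while reacting”. The simulation gives 34.2% for Wednesday's and 34.3% for Thursday's, so all alike.

At the end the two products together make 60.7% in Wednesday's flask and 68.8% in Thursday's, both below the share. After 20.0 h, left-handed product reads 37.1% and 37.6%, close to 37.6%. The neighbour with 0.037 M of partner has a share of 18.7%, and its two products reach 18.0%, of which 11.0% is left-handed. Its free partner is down to 0.54% of its charge, while 67% of the charged left-handed substrate is still there.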